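## Analysis of the target

The target is a 2-O-alkylated propane-1,3-diol whose eight-carbon chain ends at C-10 of a tetracyclo[6.4.0.0^{2,7}.0^{3,6}]dodecane. Cyclohexane ring A (C-1, C-8 to C-12) is fused to three linearly fused cyclobutanes: ring B (C-1, C-2, C-7, C-8), ring C (C-2, C-3, C-6, C-7) and ring D (C-3 to C-6). There are seven stereocentres, (1R,2S,3S,6R,7R,8S,10S). The six ring-fusion methines are cis at every fusion bond (C-1/C-8, C-2/C-7, C-3/C-6) with neighbouring rings anti, which gives a staircase. C-10 carries the chain cis to ring B. Without the chain the hydrocarbon is meso (a mirror plane cuts the midpoints of C-1–C-8, C-2–C-7, C-3–C-6 and C-4–C-5), so C-10 alone makes the molecule chiral and the absolute configuration can be brought in by desymmetrising a meso intermediate. The sensitive part is the pair of bicyclo[2.2.0]hexane units: they are thermally labile, open by β-scission when a radical sits next to them, and can suffer σ-bond insertion or hydrogenolysis on noble metals; the ether and the diol are robust. The difficulty is that the ladder has no functional group to direct bond formation, that three contiguous four-membered rings must be made in the cis,anti,cis pattern, and that C-10 is remote from every controlling element. The strategy rests on the four parallel rung bonds C-1–C-8, C-2–C-7, C-3–C-6 and C-4–C-5. They lie between the rails C-1–C-2–C-3–C-4 and C-8–C-7–C-6–C-5, each of which has the backbone of an (E,E)-1,3-diene, so the ladder is two stacked dienes joined face to face, with ring A closed by a four-carbon bridge between the rail ends C-1 and C-8.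

## Retrosynthetic reasoning

**24 from 23.** Only the two acetal C–O bonds are cut. An acid-labile acetal is preferred to benzyl ethers so that no hydrogenolysis catalyst meets the strained ladder at the end. The forward step needs dilute acid only.

**23 from 22, and 22 from 16 and 20.** The bond between C-10 and the first chain carbon is cut, as a C=C bond. It is the only bond that separates the symmetrical hydrocarbon from the chain, so the cut returns ketone 16 (meso ladder core) and phosphonium salt 20. Forward, the ylide 21 gives alkene 22, and hydrogenation must then deliver hydrogen to C-10 from the face anti to ring B. Salt 20 comes from bromide 19 (C–P bond), and 19 from the commercial alcohol 17 and dibromide 18 (C–O bond).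

**16 from 15, and 15 from 13.** The oxygen at C-10 is removed to reveal the meso alkene 13. Oxygenating one of its two enantiotopic olefinic carbons fixes the absolute sense of all six ring-fusion centres at once, so nothing earlier has to be enantioselective. Forward, an asymmetric hydroboration through borane 14 gives alcohol 15, and oxidation gives 16. The carbinol centre is sacrificial.

**13 from 11, and 11 from 10.** Two C–H bonds at C-4 and C-5 are exchanged for C–CO2H bonds, and the diacid 11 is tied up as the cyclic diester 10 of diol 7. The carboxyl groups turn the rails into dienoates and give the anchor for a removable clamp. Forward, saponification and a double radical decarboxylation through 12 are needed.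

**10 from 8 (key disconnection).** All four rung bonds are cut. The rungs are the only bonds shared by two rings, so this one cut removes rings A to D and all six permanent stereocentres and leads to the achiral macrocycle 8. In 8 the two (E,E)-dienoate rails are held by a (Z)-butenylene tether (the future C-9 to C-12) at one end and by the diester clamp at the other. Forward, a sensitised photocascade through 9 must join the δ, γ, β and α carbon pairs in register. The clamp must not have a triplet state below that of an isolated enoate.

**8 from 6 and 7; 6 from 5; 5 from 3 and 4; 3 from 2; 2 from 1.** The two ester C–O bonds are cut to diacid 6 and diol 7. Diacid 6 comes from diester 5. Cutting the C-4=C-5 and C-10=C-11 bonds of the chain gives dialdehyde 3 and two equivalents of phosphonate 4. The Z-alkene of 3 with its two flanking methylenes is a cyclohexa-1,4-diene ring cut open, which leads through diol 2 to 1 and secures the Z geometry.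

## Alternatives that were turned down

**Alternative 1: asymmetric Diels–Alder reaction for rings A and B.** The bonds C-1–C-12 and C-8–C-9 are cut. Forward, the 2-substituted buta-1,3-diene A1, which already carries the ether chain, adds to cyclobut-2-en-1-one A2 under a chiral oxazaborolidinium Lewis acid (N-protonated B-aryl oxazaborolidine from α,α-diphenylprolinol) to give the bicyclic ketone A3.
- For it: the step belongs to a known reaction class, and the strained enone is a strong dienophile. The "para" orientation puts the chain at the right carbon. The A/B fusion is set catalytically with absolute control. The chain arrives convergently, and the endocyclic trisubstituted alkene of A3 should be hydrogenated from the convex face with better bias than the exocyclic alkene 22.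
- Against it: only two of the skeletal C–C bonds and two stereocentres are made. Rings C and D (four bonds, four stereocentres) must be grown from the cyclobutanone by repeated cyclobutene formation and photocycloaddition, in the presence of the chain and its benzyl ethers. A2 is labile and must be prepared.
- Comparison: Alternative 1 is stronger on absolute stereocontrol and on C-10. The chosen strategy instead forms all four rings and six permanent stereocentres in one step from a symmetrical precursor, and pays with a late desymmetrisation.

**Alternative 2: cyclooctatetraene–maleic anhydride adduct.** The A/B fusion bond is traced back to a 6π closure and two ring A bonds to a [4+2] addition. Forward, heated cyclooctatetraene A4 reacts through its valence isomer bicyclo[4.2.0]octa-2,4,7-triene A5 with maleic anhydride A6 to give the meso anhydride A7.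
- For it: the step is a classical one-step reaction of cheap materials. The meso anhydride can be opened enantioselectively by known desymmetrising alcoholysis. The endo rule places the carboxyl carbon that would become the chain anchor on the same face of the future ring A as ring B, so the C-10 relation is set by the cycloaddition and not by a late hydrogenation. Ring B arrives as a cyclobutene ready for further [2+2] growth.
- Against it: three carbons that the target lacks (the two of the etheno bridge and one carboxyl carbon) must be excised. Rings C and D still need two further photocycloadditions with regeneration of a cyclobutene in between. The linear sequence is long.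
- Comparison: Alternative 2 is stronger in that every step is known and in the control of C-10. The chosen strategy offers far better step and atom economy, since nothing but two carboxyl groups is built in and taken out again.

**Alternative 3: 4π photo-electrocyclisation for the C/D fusion.** The bond C-3–C-6 is cut. Forward, the tricyclic triene A8, whose cyclohexa-1,3-diene is fused to ring B, closes on irradiation between the diene termini to the ladder diene A9 (ring D as cyclobutene).
- For it: the reaction type is known for bicyclo[4.2.0]octa-2,4-dienes. The disrotatory mode guarantees the cis C/D fusion. There is no clamp to attach and no decarboxylation. A9 is one chemoselective reduction away from 13, so the end game would be the same.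
- Against it: A8 requires ring A to be annulated onto the cyclobutene bond of A5, which is a minor equilibrium partner of A4 and prefers to react as a diene. The excited diene can also fragment by cycloreversion into an arene and 1, or open to a triene. Ring D must form anti to ring B with only modest bias. The two alkenes of A9 must be told apart.
- Comparison: Alternative 3 is as strong or stronger in step count after the key step. The chosen strategy offers a precursor that is assembled in five reliable steps and a single operation that sets all ring fusions under the control of tether and clamp.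

Key step: step 6

**Remarks before the steps.**
- Locants C-1 to C-12 refer to the tetracyclododecane numbering used above. "Chain locants" refer to the C14 chain of 5, 6 and 8; chain C-5/C-10, C-4/C-11, C-3/C-12 and C-2/C-13 become ladder C-1/C-8, C-2/C-7, C-3/C-6 and C-4/C-5.
- Clamp: the aliphatic diol 7 is used. A peri-diol such as naphthalene-1,8-diol would be more rigid, but its triplet (about 60 kcal/mol) lies below that of the isolated enoates (about 72–74 kcal/mol) and would quench the second cycloaddition.
- Assumption: the sense of induction of (+)-diisopinocampheylborane is taken from the empirical model for cis-disubstituted alkenes; if the sense were opposite, the antipodal reagent would be used.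

## Route

Step 1
Reactants: 1 cyclohexa-1,4-diene
Product: 2 cis-cyclohex-4-ene-1,2-diol (meso)
Conditions: OsO4 (0.5 mol %), NMO (1 equiv), 1 in 2.5-fold excess, acetone/H2O, 0 °C to rt
Reagents that add atoms: N-methylmorpholine N-oxide, C[N+]1([O-])CCOCC1; water, O
Why: Upjohn dihydroxylation; the suprafacial osmylation fixes the cis diol, and the excess of the cheap diene should hold back tetraol formation because the two alkenes react independently.

Step 2
Reactants: 2 cis-cyclohex-4-ene-1,2-diol
Product: 3 (Z)-hex-3-enedial
Conditions: NaIO4 on silica gel, CH2Cl2, 0 °C; filtered, dried solution used at once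
Reagents that add atoms: none
Why: Malaprade glycol cleavage through a cyclic periodate ester; the Z geometry is that of the ring alkene and is carried over unchanged, and the neutral, cold conditions should spare the β,γ-unsaturated dialdehyde from conjugation.

Step 3
Reactants: 3 (Z)-hex-3-enedial; 4 triethyl 4-phosphonocrotonate (2.4 equiv)
Product: 5 diethyl (2E,4E,7Z,10E,12E)-tetradeca-2,4,7,10,12-pentaenedioate
Conditions: LiN(SiMe3)2, THF, −78 °C to −20 °C
Reagents that add atoms: none
Why: Twofold Horner–Wadsworth–Emmons olefination with the lithiated allylic phosphonate; reversible addition and syn elimination of phosphate favour the E alkene at chain C-4/C-5 and C-10/C-11, the E crotonate bond and the Z alkene of 3 are carried through, and addition at −78 °C should outrun enolisation of the aldehyde.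

Step 4
Reactants: 5 diethyl (2E,4E,7Z,10E,12E)-tetradeca-2,4,7,10,12-pentaenedioate
Product: 6 (2E,4E,7Z,10E,12E)-tetradeca-2,4,7,10,12-pentaenedioic acid
Conditions: LiOH (4 equiv), THF/H2O, 0 °C to rt; then 1 M HCl to pH 3
Reagents that add atoms: lithium hydroxide, [Li+].[OH-]
Why: Saponification by acyl–oxygen cleavage; at or below room temperature hydroxide is not expected to deprotonate the doubly allylic chain C-6/C-9 methylenes at a competitive rate, so the skipped pentaene should survive.

Step 5
Reactants: 6 (2E,4E,7Z,10E,12E)-tetradeca-2,4,7,10,12-pentaenedioic acid; 7 2,2-dimethylpropane-1,3-diol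
Product: 8 2,2-dimethylpropane-1,3-diyl (2E,4E,7Z,10E,12E)-tetradeca-2,4,7,10,12-pentaenedioate (19-membered cyclic diester)
Conditions: EDC·HCl, DMAP, DMAP·HCl, CH2Cl2, 40 °C; 6 and 7 in THF added over 16 h (final 1 mM)
Reagents that add atoms: none
Why: Steglich-type double esterification under Keck high-dilution conditions; the first ester forms intermolecularly and the second closes the 19-membered ring, helped by the gem-dimethyl group of 7 and by slow addition that keeps the open-chain hydroxy acid dilute.

Step 6
Reactants: 8 2,2-dimethylpropane-1,3-diyl (2E,4E,7Z,10E,12E)-tetradeca-2,4,7,10,12-pentaenedioate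
Product: 10 2,2-dimethylpropane-1,3-diyl meso-cis,anti,cis,anti,cis-tetracyclo[6.4.0.0^{2,7}.0^{3,6}]dodec-10-ene-4,5-dicarboxylate (cyclic diester; ester carbons cis to each other and anti to ring C), via cis-dialkenylcyclobutane diester 9 (not isolated)
Conditions: xanthone (20 mol %), degassed MeCN (1 mM), 365 nm LEDs, −35 °C
Reagents that add atoms: none
Why: Proposed new method: triplet energy transfer from xanthone (about 74 kcal/mol) to one dienoate (about 55–58 kcal/mol) gives a twisted diene triplet whose δ-carbon C-5 (chain locants of 8) bonds to C-10 of the ground-state dienoate stacked on it, the bis-allyl 1,4-biradical closes at C-4/C-11 after intersystem crossing to give 9, and a second energy transfer, now to an isolated enoate (about 72–74 kcal/mol, which is why a sensitiser of this energy and a clamp without a low-lying triplet are used), triggers the transannular enoate–enoate [2+2] through the bis(α-ester) biradical formed by C-3/C-12 bonding, which closes at C-2/C-13. The closest known reaction types are the triplet-sensitised [2+2] cycloaddition of 1,3-dienes to vinylcyclobutanes, the intramolecular photocycloaddition of diol-tethered unsaturated esters and the photodimerisation of stacked polyenes to ladderanes on rigid scaffolds or in crystals; two successive [2+2] events inside one macrocyclic bis-dienoate are not known. Ring A closes by 6-exo attack of C-5 on C-10 across the four-carbon Z-butenylene tether, ring B by recombination of the 1,4-biradical at C-4/C-11, ring C by bonding of the β-carbons C-3/C-12 that the cis-substituted ring B holds about 3 Å apart, and ring D by recombination of the two ester-stabilised radicals at C-2/C-13, which the clamp keeps within reach. The cis relation at each rung (C-5/C-10, C-4/C-11, C-3/C-12, C-2/C-13) is set by bonding between atoms that face each other in the in-register stack enforced by the tether at one end and the clamp at the other; the anti relation of neighbouring rings is set by the E geometry and s-trans conformation of each chain, which place successive rail atoms on opposite sides of each new four-membered ring, and corresponds to the less hindered exo placement of both arms on the cis-bicyclo[4.2.0]octene of 9. The step needs intramolecular over intermolecular reaction (1 mM), 1,2-closure of the bis-allyl biradical rather than [4+2] or [4+4] closure (transoid allyl termini would have to give trans double bonds in a six- or eight-membered ring), straight rather than crossed addition in the second stage (parallel clamping and formation of the doubly stabilised biradical), and survival of the tether Z-alkene and of the ring A alkene (triplet energies near 79–81 kcal/mol, above that of the sensitiser). E/Z isomerisation of the dienoate triplets is reversible under sensitisation whereas cycloaddition is not, so isomerised material should be fed back, and −35 °C suppresses the Cope rearrangement of the cis-dialkenylcyclobutane 9. The two ester-bearing centres are set cis and exo but are sacrificial, since both carboxyl groups are removed in step 8.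

Step 7
Reactants: 10 2,2-dimethylpropane-1,3-diyl meso-tetracyclo[6.4.0.0^{2,7}.0^{3,6}]dodec-10-ene-4,5-dicarboxylate
Product: 11 meso-cis,anti,cis,anti,cis-tetracyclo[6.4.0.0^{2,7}.0^{3,6}]dodec-10-ene-4,5-dicarboxylic acid (carboxyl groups cis, anti to ring C)
Conditions: LiOH (6 equiv), THF/MeOH/H2O, 40 °C; then 1 M HCl
Reagents that add atoms: lithium hydroxide, [Li+].[OH-]
Why: Saponification of the strained nine-membered dilactone releases the clamp diol and the cis diacid; any epimerisation at C-4/C-5 would be harmless because both centres lose their substituent in step 8.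

Step 8
Reactants: 11 meso-tetracyclo[6.4.0.0^{2,7}.0^{3,6}]dodec-10-ene-4,5-dicarboxylic acid
Product: 13 meso-cis,anti,cis,anti,cis-tetracyclo[6.4.0.0^{2,7}.0^{3,6}]dodec-10-ene, via bis(thiohydroxamate) ester 12 (not isolated)
Conditions: 1-hydroxypyridine-2(1H)-thione, EDC·HCl, DMAP (cat.), CH2Cl2, 0 °C, dark; then t-BuSH (20 equiv), tungsten lamp, 0–10 °C
Reagents that add atoms: none
Why: Barton reductive decarboxylation; photolysis of the thiohydroxamate esters gives acyloxy and then secondary cyclobutyl radicals, which the thiol, in large excess and at low temperature, should trap faster than they can open into ring C. No stereocentre is formed because C-4 and C-5 become methylene groups.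

Step 9
Reactants: 13 meso-tetracyclo[6.4.0.0^{2,7}.0^{3,6}]dodec-10-ene
Product: 15 (10R)-cis,anti,cis,anti,cis-tetracyclo[6.4.0.0^{2,7}.0^{3,6}]dodecan-10-ol (hydroxyl anti to ring B), via diisopinocampheyl(alkyl)borane 14 (not isolated)
Conditions: (+)-Ipc2BH (from (−)-α-pinene), THF, −25 °C to 0 °C; then NaOH, 30% H2O2, 0 °C to rt; chromatography
Reagents that add atoms: hydrogen peroxide, OO
Why: Asymmetric hydroboration–oxidation of a meso cis-alkene (desymmetrisation); syn addition from the convex face, anti to ring B, together with the reagent preference predicted by the empirical model for cis-alkenes should place boron and then oxygen (retention) on C-10 with R configuration. The carbinol centre is sacrificial, what counts is which olefinic carbon is oxidised; the minor concave-face adduct carries oxygen on the other carbon, is a diastereomer of 15 and can be removed by chromatography.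

Step 10
Reactants: 15 (10R)-tetracyclo[6.4.0.0^{2,7}.0^{3,6}]dodecan-10-ol
Product: 16 cis,anti,cis,anti,cis-tetracyclo[6.4.0.0^{2,7}.0^{3,6}]dodecan-10-one (single enantiomer)
Conditions: Dess–Martin periodinane, NaHCO3, CH2Cl2, 0 °C to rt
Reagents that add atoms: none
Why: Dess–Martin oxidation under buffered, neutral conditions; there is no stereocentre α to the new carbonyl group, so the six ring-fusion centres are untouched and 16 is chiral only through the position of the carbonyl group.

Step 11
Reactants: 17 2,2-dimethyl-1,3-dioxan-5-ol; 18 1,8-dibromooctane (4 equiv)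
Product: 19 5-[(8-bromooctyl)oxy]-2,2-dimethyl-1,3-dioxane
Conditions: NaH, DMF, 0 °C to rt
Reagents that add atoms: none
Why: Williamson ether synthesis; the secondary alkoxide displaces one primary bromide, and the excess of dibromide suppresses double alkylation.

Step 12
Reactants: 19 5-[(8-bromooctyl)oxy]-2,2-dimethyl-1,3-dioxane
Product: 20 {8-[(2,2-dimethyl-1,3-dioxan-5-yl)oxy]octyl}triphenylphosphonium bromide
Conditions: PPh3, MeCN, 80 °C
Reagents that add atoms: triphenylphosphine, c1ccc(cc1)P(c1ccccc1)c1ccccc1
Why: Quaternisation of the phosphine by the primary bromide (SN2) under neutral conditions that the acetonide tolerates.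

Step 13
Reactants: 16 tetracyclo[6.4.0.0^{2,7}.0^{3,6}]dodecan-10-one; 20 {8-[(2,2-dimethyl-1,3-dioxan-5-yl)oxy]octyl}triphenylphosphonium bromide
Product: 22 5-{[8-(cis,anti,cis,anti,cis-tetracyclo[6.4.0.0^{2,7}.0^{3,6}]dodecan-10-ylidene)octyl]oxy}-2,2-dimethyl-1,3-dioxane (E/Z mixture), via phosphonium ylide 21 (not isolated)
Conditions: NaN(SiMe3)2, THF, 0 °C; then 16, −78 °C to rt
Reagents that add atoms: none
Why: Wittig olefination with a non-stabilised ylide; the unhindered ketone has no epimerisable centre, and the E/Z mixture at the exocyclic trisubstituted alkene is of no consequence because both isomers give the same product in step 14.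

Step 14
Reactants: 22 5-{[8-(tetracyclo[6.4.0.0^{2,7}.0^{3,6}]dodecan-10-ylidene)octyl]oxy}-2,2-dimethyl-1,3-dioxane
Product: 23 5-({8-[(1R,2S,3S,6R,7R,8S,10S)-tetracyclo[6.4.0.0^{2,7}.0^{3,6}]dodecan-10-yl]octyl}oxy)-2,2-dimethyl-1,3-dioxane
Conditions: H2 (1 atm), [Ir(cod)(PCy3)(py)]PF6 (5 mol %), CH2Cl2, 0 °C to rt
Reagents that add atoms: none
Why: Homogeneous hydrogenation with Crabtree's catalyst, which reduces trisubstituted alkenes without attacking strained σ bonds; in the preferred ring A conformer the C-7–C-8 bond is axial and shields the concave face at C-10, so hydrogen should be delivered from the convex face, anti to ring B, which places the chain cis to ring B (10S).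

Step 15
Reactants: 23 5-({8-[(1R,2S,3S,6R,7R,8S,10S)-tetracyclo[6.4.0.0^{2,7}.0^{3,6}]dodecan-10-yl]octyl}oxy)-2,2-dimethyl-1,3-dioxane
Product: 24 2-({8-[(1R,2S,3S,6R,7R,8S,10S)-tetracyclo[6.4.0.0^{2,7}.0^{3,6}]dodecan-10-yl]octyl}oxy)propane-1,3-diol (CNP0193334.1)
Conditions: 1 M HCl, THF/MeOH, rt
Reagents that add atoms: none
Why: Acid-catalysed acetonide hydrolysis; the ether, the saturated ladder and all stereocentres are inert to dilute acid at room temperature.

## Compound list

1 | cyclohexa-1,4-diene | C1=CCC=CC1 | starting material
2 | cis-cyclohex-4-ene-1,2-diol (meso) | O[C@@H]1CC=CC[C@@H]1O | intermediate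
3 | (Z)-hex-3-enedial | O=CC/C=C\CC=O | intermediate
4 | triethyl 4-phosphonocrotonate | CCOC(=O)/C=C/CP(=O)(OCC)OCC | starting material
5 | diethyl (2E,4E,7Z,10E,12E)-tetradeca-2,4,7,10,12-pentaenedioate | CCOC(=O)/C=C/C=C/C/C=C\C/C=C/C=C/C(=O)OCC | intermediate
6 | (2E,4E,7Z,10E,12E)-tetradeca-2,4,7,10,12-pentaenedioic acid | OC(=O)/C=C/C=C/C/C=C\C/C=C/C=C/C(=O)O | intermediate
7 | 2,2-dimethylpropane-1,3-diol | CC(C)(CO)CO | starting material
8 | 2,2-dimethylpropane-1,3-diyl (2E,4E,7Z,10E,12E)-tetradeca-2,4,7,10,12-pentaenedioate (19-membered cyclic diester) | O=C1/C=C/C=C/C/C=C\C/C=C/C=C/C(=O)OCC(C)(C)CO1 | intermediate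
9 | 2,2-dimethylpropane-1,3-diyl (2E,2'E)-3,3'-(cis-bicyclo[4.2.0]oct-3-ene-7,8-diyl)di(prop-2-enoate) (cyclic diester; arms cis to each other, anti to ring A) | C1=CC[C@@H]2[C@H](C1)[C@H]1/C=C/C(=O)OCC(C)(C)COC(=O)/C=C/[C@@H]21 | intermediate
10 | 2,2-dimethylpropane-1,3-diyl meso-cis,anti,cis,anti,cis-tetracyclo[6.4.0.0^{2,7}.0^{3,6}]dodec-10-ene-4,5-dicarboxylate (cyclic diester) | C1=CC[C@@H]2[C@H](C1)[C@H]1[C@@H]3[C@H]4C(=O)OCC(C)(C)COC(=O)[C@H]4[C@@H]3[C@@H]21 | intermediate
11 | meso-cis,anti,cis,anti,cis-tetracyclo[6.4.0.0^{2,7}.0^{3,6}]dodec-10-ene-4,5-dicarboxylic acid | C1=CC[C@@H]2[C@H](C1)[C@H]1[C@@H]3[C@@H](C(=O)O)[C@@H](C(=O)O)[C@@H]3[C@@H]21 | intermediate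
12 | bis(2-thioxopyridin-1(2H)-yl) meso-tetracyclo[6.4.0.0^{2,7}.0^{3,6}]dodec-10-ene-4,5-dicarboxylate | C1=CC[C@@H]2[C@H](C1)[C@H]1[C@@H]3[C@@H](C(=O)ON4C=CC=CC4=S)[C@@H](C(=O)ON4C=CC=CC4=S)[C@@H]3[C@@H]21 | intermediate
13 | meso-cis,anti,cis,anti,cis-tetracyclo[6.4.0.0^{2,7}.0^{3,6}]dodec-10-ene | C1=CC[C@@H]2[C@H](C1)[C@H]1[C@@H]3CC[C@@H]3[C@@H]21 | intermediate
14 | diisopinocampheyl(tetracyclo[6.4.0.0^{2,7}.0^{3,6}]dodecan-10-yl)borane (boron anti to ring B; isopinocampheyl groups from (−)-α-pinene) | B([C@@H]1CC[C@@H]2[C@H](C1)[C@H]1[C@@H]3CC[C@@H]3[C@@H]21)([C@H]1C[C@H]2C[C@@H]([C@@H]1C)C2(C)C)[C@H]1C[C@H]2C[C@@H]([C@@H]1C)C2(C)C | intermediate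
15 | (10R)-cis,anti,cis,anti,cis-tetracyclo[6.4.0.0^{2,7}.0^{3,6}]dodecan-10-ol (hydroxyl anti to ring B) | O[C@@H]1CC[C@@H]2[C@H](C1)[C@H]1[C@@H]3CC[C@@H]3[C@@H]21 | intermediate
16 | cis,anti,cis,anti,cis-tetracyclo[6.4.0.0^{2,7}.0^{3,6}]dodecan-10-one | O=C1CC[C@@H]2[C@H](C1)[C@H]1[C@@H]3CC[C@@H]3[C@@H]21 | intermediate
17 | 2,2-dimethyl-1,3-dioxan-5-ol | CC1(C)OCC(O)CO1 | starting material
18 | 1,8-dibromooctane | BrCCCCCCCCBr | starting material
19 | 5-[(8-bromooctyl)oxy]-2,2-dimethyl-1,3-dioxane | CC1(C)OCC(CO1)OCCCCCCCCBr | intermediate
20 | {8-[(2,2-dimethyl-1,3-dioxan-5-yl)oxy]octyl}triphenylphosphonium bromide | CC1(C)OCC(CO1)OCCCCCCCC[P+](c1ccccc1)(c1ccccc1)c1ccccc1.[Br-] | intermediate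
21 | {8-[(2,2-dimethyl-1,3-dioxan-5-yl)oxy]octylidene}triphenylphosphorane | CC1(C)OCC(CO1)OCCCCCCCC=P(c1ccccc1)(c1ccccc1)c1ccccc1 | intermediate
22 | 5-{[8-(cis,anti,cis,anti,cis-tetracyclo[6.4.0.0^{2,7}.0^{3,6}]dodecan-10-ylidene)octyl]oxy}-2,2-dimethyl-1,3-dioxane (E/Z mixture at the exocyclic alkene) | CC1(C)OCC(CO1)OCCCCCCCC=C1CC[C@@H]2[C@H](C1)[C@H]1[C@@H]3CC[C@@H]3[C@@H]21 | intermediate
23 | 5-({8-[(1R,2S,3S,6R,7R,8S,10S)-tetracyclo[6.4.0.0^{2,7}.0^{3,6}]dodecan-10-yl]octyl}oxy)-2,2-dimethyl-1,3-dioxane | CC1(C)OCC(CO1)OCCCCCCCC[C@H]1CC[C@@H]2[C@H](C1)[C@H]1[C@@H]3CC[C@@H]3[C@@H]21 | intermediate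
24 | 2-({8-[(1R,2S,3S,6R,7R,8S,10S)-tetracyclo[6.4.0.0^{2,7}.0^{3,6}]dodecan-10-yl]octyl}oxy)propane-1,3-diol | OCC(CO)OCCCCCCCC[C@H]1CC[C@@H]2[C@H](C1)[C@H]1[C@@H]3CC[C@@H]3[C@@H]21 | target

## Step count and least certain steps

Total: 15 steps. Longest linear sequence: 13 steps (steps 1–10 and 13–15). The chain branch (steps 11 and 12) joins at step 13.

**Step 6 (key step, proposed new method).**
- What may go wrong: the cascade may stop after the first cycloaddition because energy transfer to the isolated enoates is inefficient. The second stage may follow the crossed (rule-of-five) mode instead of the straight one. E/Z isomerisation of the dienoate may outrun cycloaddition, so that out-of-register or trans-fused adducts and oligomers form. All of these follow from the fact that the excited states are short-lived, twisted triplets whose bond formation is stepwise.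
- Fallback (known chemistry, one rung pair at a time): it sets out from 1 and comes back at 11. Sensitised [2+2] photocycloaddition of maleic anhydride A6 to one double bond of 1 (acetophenone, EtOAc) should give cis-bicyclo[4.2.0]oct-3-ene-7,8-dicarboxylic anhydride F1. Hydrolysis and oxidative bis-decarboxylation with Pb(OAc)4 in pyridine give cis-bicyclo[4.2.0]octa-3,7-diene F2. A second photocycloaddition of A6, to the strained cyclobutene from its exo face, gives the tricyclic anhydride F3, bis-decarboxylation gives the tricyclic diene F4, and a third cycloaddition gives the tetracyclic anhydride F5, whose hydrolysis yields 11. The price is five more steps and a cyclobutene-versus-cyclohexene chemoselectivity question in the second and third cycloadditions.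

**Step 3 (double olefination).**
- What may go wrong: the basic phosphonate anion may enolise the dialdehyde and move its double bond into conjugation before both olefinations are complete, and E selectivity at the new alkenes may be eroded.
- Fallback: it sets out from 3 and comes back at 5. Two successive Wittig homologations with neutral stabilised ylides are used: (triphenylphosphoranylidene)acetaldehyde gives (2E,5Z,8E)-deca-2,5,8-trienedial F6, and ethyl (triphenylphosphoranylidene)acetate then gives 5.

**Step 5 (macrocyclisation).**
- What may go wrong: intermolecular esterification may outpace ring closure and give linear and cyclic oligomers, because both ester bonds are formed from flexible partners.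
- Fallback: it sets out from 7 (with 3) and comes back at 8, closing the ring by C=C formation instead. Acylation of 7 with (E)-4-bromobut-2-enoyl chloride gives the bis(4-bromocrotonate) F7. Arbuzov reaction with P(OEt)3 gives the bis-phosphonate F8. Slow addition of 3 to F8 with LiCl and DBU in MeCN at high dilution (Masamune–Roush conditions) closes the ring by a double Horner–Wadsworth–Emmons reaction to 8.

**Step 8 (double Barton decarboxylation).**
- What may go wrong: the cis diacid may close to the cyclic anhydride during activation, so that only one carboxyl group is converted at a time. The cyclobutyl radical may undergo β-scission into ring C before hydrogen transfer. Thiyl radicals may add to the ring A alkene.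
- Fallback: it sets out from 11 and comes back at 13. Oxidative bis-decarboxylation with Pb(OAc)4 in pyridine at 50 °C gives the ladder diene F9 (identical with A9). Diimide (potassium azodicarboxylate, AcOH, MeOH, 0 °C) then reduces the strained cyclobutene in preference to the cyclohexene and gives 13.

**Step 9 (desymmetrising hydroboration).**
- What may go wrong: the bulky reagent may react slowly with the cyclohexene-type alkene and lose α-pinene to give a less selective monoalkylborane. Facial discrimination by the remote ring B may be modest. Both would lower the enantiomeric purity of 16.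
- Fallback: it sets out from 13 and comes back at 15. Epoxidation with mCPBA gives the meso epoxide F10 (oxygen anti to ring B; the other face isomer is a separable diastereomer). Enantioselective β-elimination with a chiral lithium amide, for example lithium bis(1-phenylethyl)amide of the appropriate configuration, removes the proton at C-12 and gives the allylic alcohol F11. Diimide reduction of its alkene gives 15.

**Step 14 (hydrogenation at C-10).**
- What may go wrong: facial selectivity at the exocyclic alkene may be poor, because the bias comes only from the conformational preference of ring A and the two C-10 epimers would be hard to separate.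
- Fallback: it sets out from 15 (with 19) and comes back at 23. The stereospecific alternative uses the convex hydroxyl of 15: tosylation gives the tosylate F12, and the Grignard reagent F13 is prepared from 19 with Mg in THF. Coupling catalysed by CuI with TMEDA and LiOMe proceeds by SN2 displacement with inversion and places the chain cis to ring B, giving 23.

## Further compounds

F1 | step 6 | cis-bicyclo[4.2.0]oct-3-ene-7,8-dicarboxylic anhydride (anhydride ring anti to ring A) | C1=CC[C@@H]2[C@H](C1)[C@H]1C(=O)OC(=O)[C@@H]21
F2 | step 6 | cis-bicyclo[4.2.0]octa-3,7-diene | C1=CC[C@@H]2[C@H](C1)C=C2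
F3 | step 6 | cis,anti,cis-tricyclo[4.4.0.0^{2,5}]dec-8-ene-3,4-dicarboxylic anhydride | C1=CC[C@@H]2[C@H](C1)[C@H]1[C@@H]3C(=O)OC(=O)[C@@H]3[C@@H]21
F4 | step 6 | cis,anti,cis-tricyclo[4.4.0.0^{2,5}]deca-3,8-diene | C1=CC[C@@H]2[C@H](C1)[C@H]1C=C[C@@H]21
F5 | step 6 | meso-cis,anti,cis,anti,cis-tetracyclo[6.4.0.0^{2,7}.0^{3,6}]dodec-10-ene-4,5-dicarboxylic anhydride | C1=CC[C@@H]2[C@H](C1)[C@H]1[C@@H]3[C@H]4C(=O)OC(=O)[C@H]4[C@@H]3[C@@H]21
F6 | step 3 | (2E,5Z,8E)-deca-2,5,8-trienedial | O=C/C=C/C/C=C\C/C=C/C=O
F7 | step 5 | 2,2-dimethylpropane-1,3-diyl bis[(E)-4-bromobut-2-enoate] | BrC/C=C/C(=O)OCC(C)(C)COC(=O)/C=C/CBr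
F8 | step 5 | 2,2-dimethylpropane-1,3-diyl bis[(E)-4-(diethoxyphosphoryl)but-2-enoate] | CCOP(=O)(OCC)C/C=C/C(=O)OCC(C)(C)COC(=O)/C=C/CP(=O)(OCC)OCC
F9 | step 8 | meso-cis,anti,cis,anti,cis-tetracyclo[6.4.0.0^{2,7}.0^{3,6}]dodeca-4,10-diene | C1=CC[C@@H]2[C@H](C1)[C@H]1[C@@H]3C=C[C@@H]3[C@@H]21
F10 | step 9 | meso-10,11-epoxy-cis,anti,cis,anti,cis-tetracyclo[6.4.0.0^{2,7}.0^{3,6}]dodecane (oxygen anti to ring B) | C1[C@@H]2O[C@@H]2C[C@@H]3[C@H]1[C@H]1[C@@H]4CC[C@@H]4[C@@H]31
F11 | step 9 | (10S)-cis,anti,cis,anti,cis-tetracyclo[6.4.0.0^{2,7}.0^{3,6}]dodec-11-en-10-ol (hydroxyl anti to ring B) | O[C@@H]1C=C[C@@H]2[C@H](C1)[C@H]1[C@@H]3CC[C@@H]3[C@@H]21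
F12 | step 14 | (10R)-cis,anti,cis,anti,cis-tetracyclo[6.4.0.0^{2,7}.0^{3,6}]dodecan-10-yl 4-methylbenzenesulfonate | Cc1ccc(cc1)S(=O)(=O)O[C@@H]1CC[C@@H]2[C@H](C1)[C@H]1[C@@H]3CC[C@@H]3[C@@H]21
F13 | step 14 | {8-[(2,2-dimethyl-1,3-dioxan-5-yl)oxy]octyl}magnesium bromide | CC1(C)OCC(CO1)OCCCCCCCC[Mg]Br
A1 | alternative 1 | 2-{8-[1,3-bis(benzyloxy)propan-2-yloxy]octyl}buta-1,3-diene | C=CC(=C)CCCCCCCCOC(COCc1ccccc1)COCc1ccccc1
A2 | alternative 1 | cyclobut-2-en-1-one | O=C1C=CC1
A3 | alternative 1 | 3-{8-[1,3-bis(benzyloxy)propan-2-yloxy]octyl}-cis-bicyclo[4.2.0]oct-3-en-7-one | C(c1ccccc1)OCC(COCc1ccccc1)OCCCCCCCCC1=CC[C@@H]2[C@H](C1)CC2=O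
A4 | alternative 2 | cyclooctatetraene | C1=CC=CC=CC=C1
A5 | alternative 2 | cis-bicyclo[4.2.0]octa-2,4,7-triene | C1=C[C@H]2C=C[C@H]2C=C1
A6 | alternative 2 | maleic anhydride | O=C1OC(=O)C=C1
A7 | alternative 2 | meso-tricyclo[4.2.2.0^{2,5}]deca-3,7-diene-9,10-dicarboxylic anhydride (endo anhydride, cyclobutene syn to the etheno bridge) | O=C1OC(=O)[C@@H]2[C@H]1[C@@H]1C=C[C@H]2[C@H]2C=C[C@@H]12
A8 | alternative 3 | meso-cis,anti,cis-tricyclo[6.4.0.0^{2,7}]dodeca-3,5,10-triene | C1=CC[C@@H]2[C@H](C1)[C@H]1C=CC=C[C@@H]21
A9 | alternative 3 | meso-cis,anti,cis,anti,cis-tetracyclo[6.4.0.0^{2,7}.0^{3,6}]dodeca-4,10-diene | C1=CC[C@@H]2[C@H](C1)[C@H]1[C@@H]3C=C[C@@H]3[C@@H]21
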